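Remark on the chemistry: the target has no stereocentre and no stereogenic double bond, so all spiro intermediates are handled as racemates. The ring B locants of the target (C1' to C6') are kept for the spiro ring throughout. The enone is therefore called a gris-5'-ene, although lowest-locant grisan numbering would run the other way round.

## Structural features

The target (C23H28O7) consists of two tetrasubstituted benzene rings held together by a single oxygen atom that links C6 of ring A to C1' of ring B. Ring A is a methyl benzoate (ester on C1) flanked by a prenyloxy group on C2 and the aryloxy group on C6, with a methyl group on C4. Ring B carries the ether oxygen on C1' between a hydroxymethyl group (C2') and a methoxy group (C6'), and a second methoxy group on C4'. The finished molecule poses no stereochemical problem, and the only stereocentres of the plan, the neighbouring C1' and C2' of the spiro intermediates, are transient. The fragile groups are three: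
- The aryl prenyl ether is lost to strong Brønsted or Lewis acids, hydrogenolysis and quinone oxidants, and undergoes Claisen rearrangement on strong heating.
- The electron-rich benzylic alcohol ionises in acid, and as an alkoxide it can reach the ring A ester and close an eight-membered lactone.
- The methyl ester is the third.

The real difficulty is the diaryl ether. All four ortho positions are substituted and both rings are electron-rich, so metal-mediated O-arylation or SNAr has little to work on, and three kinds of O-alkyl groups must end up on the right oxygen atoms. The feature exploited is that C1' bears the ether oxygen and lies para to the oxygenated C4', while the ester carbon of ring A sits ortho to that same oxygen. Tying the ester carbon to C1' gives a five-membered furanone in which C1' is the spiro carbon of a cyclohexa-2,5-dienone, and breaking that C–C bond with methoxide returns the ester and an aromatic ring B together.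

## Logic of the disconnections

**20 ⇒ 19.** The O–H of the C2' hydroxymethyl group is replaced by an O–Si bond. A free alcohol would be methylated, would add to the dienone, or would attack the ester in the preceding basic steps. The skeleton is not simplified, but every earlier step becomes safe. The forward step must liberate the alcohol without generating a free alkoxide.

**19 ⇒ 18.** The C4'O–CH3 bond is cut. This sets the C4' oxygen apart as a phenolate, the natural leaving terminus of an aromatising fragmentation. The forward step only requires that 18 be alkylated on oxygen in the flask in which it is formed.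

**18 ⇒ 17.** The ester C–OCH3 bond is cut and the ester carbon is reconnected to C1'. The tetra-ortho-substituted diaryl ether thereby becomes an ordinary alkyl aryl ether inside a five-membered ring, which removes the hardest bond from the problem. The forward step demands that methoxide attack the C3 carbonyl rather than the dienone. The gain in aromaticity of ring B must then make the C3–C1' cleavage irreversible.

**17 ⇒ 15 (through 16).** The C2'=C3' double bond is saturated. This uncovers a cyclohexenone, the retron of a cycloaddition with an oxygenated diene. The forward dehydrogenation needs enolisation at C3' only, and the oxidant must spare the prenyl alkene.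

**15 ⇒ 13 + 4 (through 14).** The bonds C1'–C6' and C2'–C3' are cut. All of ring B apart from C1', C2' and the hydroxymethyl carbon falls away as a four-carbon unit that already carries both ring B oxygen functions at the right oxidation level. This is the largest simplification of the plan: one ring, two C–C bonds. The forward step must place the acetal carbon on C1' and the CH2 terminus on C2', and no stereocontrol is needed.

**13 ⇒ 11 + 12.** The exocyclic C1'=C2' double bond is cut. It is an aldol-condensation retron and splits off the protected hydroxymethyl carbon with C2'. A silyl ether is chosen because an ester would not survive methoxide and a benzyl ether could not be removed beside the prenyl group. The forward step must be mild enough for an enolisable α-oxygenated aldehyde.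

**11 ⇒ 10.** A methoxycarbonyl group is added to C2. It is the residue of the ring-forming condensation. The forward step must remove it without hot mineral acid because of the prenyl ether.

**10 ⇒ 9.** The C2–C3 bond of the furanone is cut. This opens the five-membered ring to a diester whose aromatic ester carbon is the future ester carbon of 20. The forward cyclisation is five-membered and is driven by formation of a stabilised enolate.

**9 ⇒ 7 + 8.** The O–CH2 bond at the future bridging oxygen is cut. The critical C–O bond of the target is thus made as a simple alkylation of a phenol. The only demand is to ionise a chelated phenol.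

**7 ⇒ 5 + 6.** The O–CH2 bond of the prenyl ether is cut. The two hydroxyl groups of 5 are equivalent, so only the degree of alkylation has to be controlled.

**4 ⇒ 3.** The O–Si bond is cut. The forward step is enol silylation at the only enolisable carbon, the methyl group.

**3 ⇒ 1 + 2.** The C2–C3 bond of the enone is cut. The forward step is C-acylation of an electron-rich alkene, which needs a base that intercepts the proton before chloride dealkylates the cationic intermediate.

## Other disconnections considered

**Alternative 1:** The cut runs through ring A at C1–C2 and C3–C4.
- *Forward key step.* The 4-aryloxy-3-methoxycarbonyl-6-methyl-2-pyrone A1 would take up 1 across its C3 and C6 in an inverse-electron-demand [4+2] reaction. The bridged lactone would lose CO2 and then methanol to give the anisole ester A2.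
- *In favour.* The plan is convergent, and ring B arrives complete as the phenol A3. The crowded C–O bond is made by addition–elimination of A3 at the vinylogous acyl position C4 of a pyrone. The polarity of both partners puts the acetal carbon next to the ester-bearing carbon. No redox step and no stoichiometric palladium are needed.
- *Against.* C2 receives a methoxy group where the target has a prenyloxy group. One of three aryl methyl ethers in A2 would have to be cleaved, by an ester-directed chelating boron halide, to the phenol A4 before 6 could convert A4 into 19. That Lewis acid would meet a silyl ether and an electron-rich benzylic C–O bond. The 4-aryloxy donor and the 6-methyl group also both weaken the pyrone at the very carbon that the CH2 of 1 must attack.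
- *Comparison.* On structure the alternative is better in convergence and equal in the ease of forming the ether bond. On mechanism its regiocontrol is equal to that of the chosen plan. On step economy it is about equal, since the two corrective steps at C2 cancel the saving. It is weaker in end-game chemoselectivity, because the chosen plan never has to distinguish like ethers.

**Alternative 2:** The cut is the C1'–C2' bond of ring B.
- *Forward key step.* Base would fold the aryloxymethyl triketone A5 by aldol addition of C1' to the C2' ketone. Dehydration and enolisation would give the resorcinol acetal A6.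
- *In favour.* A5 could come from the aliphatic ester of 9 and the terminal carbanion of the dianion of the diketone acetal A7. Both new phenols of A6 are to become methoxy groups, so one exhaustive methylation suffices. Acetal hydrolysis to the aldehyde A8 and borohydride reduction would finish at 20. No silyl group, no palladium and no dehydrogenation are needed.
- *Against.* C1' is the least acidic carbon of A5, because C3' and C5' each lie between two carbonyl groups. Once C1' is deprotonated it has a five-membered Dieckmann closure onto the adjacent ring A ester open to it, which is the very reaction used on purpose in step 5. Closure through oxygen to a 4-pyranone is a further exit typical of 1,3,5-triketones.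
- *Comparison.* On step economy this plan is the better one on paper, about two steps shorter in the linear sequence. On structure it is equal, since the ether bond is again an alkylation. On mechanism it is clearly less secure, because the required bond must win against at least two easier cyclisations, whereas the polarised cycloaddition of the chosen plan has one dominant regiochemical outcome.

**Alternative 3:** The cut removes ring A at C1–C2, C5–C6 and C2–C3.
- *Forward key step.* Heating the aryl ynol ether A9 with 3-methylcyclobutenone A10 would open A10 to a vinylketene and add it [2+2] to the alkyne. Ring opening and 6π closure would then give the phenol A11 (Danheiser benzannulation).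
- *In favour.* The substitution pattern of ring A follows unambiguously from the polarity of the ynol ether. The conditions are neutral. The free phenol appears exactly where the prenyl group belongs, which is better than alternative 1 and equal to the chosen plan.
- *Against.* A9 must be made from the hindered phenol A3 through a haloalkenyl ether and an alkynyllithium. Aryloxyalkynes are weaker nucleophiles than alkoxy- or silyloxyalkynes. The alkyne carbon that must attack the ketene carries an inductively withdrawing, bulky acetal. A10 is volatile, not a stock chemical and prone to polymerise. C1 arrives at the aldehyde level, so prenylation, acetal hydrolysis, oxidation and esterification are all needed before 19 is reached.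
- *Comparison.* On structure it is equal in oxygen differentiation. On mechanism it is elegant but rests on two sensitive partners. On step economy it is longer than the chosen plan once A3, A9 and A10 are counted.

Key step: step 8

## Route

**Step 1**
Reactants: 1 1,1-dimethoxyethene; 2 acetyl chloride
Product: 3 4,4-dimethoxybut-3-en-2-one
Conditions: pyridine, CH2Cl2, 0 °C to rt
Reagents that add atoms: none
Why: C-acylation of a ketene acetal, a known reaction of these alkenes with acid chlorides; the nucleophilic CH2 of 1 attacks the N-acetylpyridinium ion and pyridine removes the proton next to the dimethoxycarbenium centre to give the push–pull enone.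

**Step 2**
Reactants: 3 4,4-dimethoxybut-3-en-2-one
Product: 4 1,1-dimethoxy-3-(trimethylsilyloxy)buta-1,3-diene
Conditions: Me3SiOTf, Et3N, Et2O, 0 °C; distilled and used at once
Reagents that add atoms: trimethylsilyl trifluoromethanesulfonate, C[Si](C)(C)OS(=O)(=O)C(F)(F)F
Why: Soft enolisation with O-silylation of a methyl ketone; the methyl group is the only carbon with removable protons, so a single 2-silyloxydiene can form.

**Step 3**
Reactants: 5 methyl 2,6-dihydroxy-4-methylbenzoate; 6 prenyl bromide
Product: 7 methyl 2-hydroxy-4-methyl-6-(3-methylbut-2-enyloxy)benzoate
Conditions: K2CO3 (1.05 equiv), 6 (1.0 equiv), acetone, reflux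
Reagents that add atoms: none
Why: Williamson etherification of one of two equivalent phenols; the hydroxyl left in 7 is chelated to the ester carbonyl and less readily ionised, which together with limiting 6 favours monoalkylation, and the polar medium favours O- over C-prenylation.

**Step 4**
Reactants: 7 methyl 2-hydroxy-4-methyl-6-(3-methylbut-2-enyloxy)benzoate; 8 methyl bromoacetate
Product: 9 methyl 2-(2-methoxy-2-oxoethoxy)-4-methyl-6-(3-methylbut-2-enyloxy)benzoate
Conditions: K2CO3, DMF, 50 °C
Reagents that add atoms: none
Why: Williamson etherification with a highly reactive α-halo ester; DMF breaks the chelate of the phenol. This easy alkylation makes the C–O bond that becomes the hindered diaryl ether linkage.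

**Step 5**
Reactants: 9 methyl 2-(2-methoxy-2-oxoethoxy)-4-methyl-6-(3-methylbut-2-enyloxy)benzoate
Product: 10 methyl 3-hydroxy-6-methyl-4-(3-methylbut-2-enyloxy)benzofuran-2-carboxylate
Conditions: NaOMe, MeOH–THF, 0 °C to reflux; then AcOH, 0 °C
Reagents that add atoms: none
Why: Dieckmann condensation closing a five-membered ring (aryloxyacetate enolate on the aromatic ester), driven by deprotonation of the product to its stabilised enolate; methoxide matches both esters, so transesterification is silent.

**Step 6**
Reactants: 10 methyl 3-hydroxy-6-methyl-4-(3-methylbut-2-enyloxy)benzofuran-2-carboxylate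
Product: 11 6-methyl-4-(3-methylbut-2-enyloxy)benzofuran-3(2H)-one
Conditions: LiCl, H2O, DMSO, 130 °C, N2
Reagents that add atoms: none
Why: Krapcho dealkoxycarbonylation of a β-keto ester: chloride dealkylates the methyl ester and the β-keto carboxylate loses CO2. The near-neutral medium replaces the usual hot mineral acid, which would endanger the prenyl ether, and the temperature stays well below that of the aromatic Claisen rearrangement.

**Step 7**
Reactants: 11 6-methyl-4-(3-methylbut-2-enyloxy)benzofuran-3(2H)-one; 12 (tert-butyldimethylsilyloxy)acetaldehyde
Product: 13 (Z)-2-[2-(tert-butyldimethylsilyloxy)ethylidene]-6-methyl-4-(3-methylbut-2-enyloxy)benzofuran-3(2H)-one (CH2OSi cis to O1)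
Conditions: neutral Al2O3, 12 (1.5 equiv), CH2Cl2, rt
Reagents that add atoms: none
Why: Knoevenagel-type aldol condensation on alumina, the standard mild entry to aurones and 2-alkylidenebenzofuranones. The Z isomer, with the substituent turned away from the C3 carbonyl, is the thermodynamic one, and the geometry has no consequence for the target.

**Step 8**
Reactants: 13 (Z)-2-[2-(tert-butyldimethylsilyloxy)ethylidene]-6-methyl-4-(3-methylbut-2-enyloxy)benzofuran-3(2H)-one; 4 1,1-dimethoxy-3-(trimethylsilyloxy)buta-1,3-diene
Product: 15 6'-methoxy-6-methyl-4-(3-methylbut-2-enyloxy)-2'-[(tert-butyldimethylsilyloxy)methyl]gris-5'-ene-3,4'-dione (racemic; C1'/C2' diastereomers not separated), via ketal silyl enol ether cycloadduct 14 (not isolated)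
Conditions: 4 (3 equiv), PhMe, 110 °C, sealed tube; then 0.1 M HCl, THF, 0 °C
Reagents that add atoms: none
Why: Normal-electron-demand Diels–Alder reaction: the HOMO of 4, raised by three oxygen donors, is largest at the unsubstituted CH2 terminus and the LUMO of 13 is largest at the exocyclic β carbon C2', so C2'–C3' bonding runs ahead of C1'–C6' bonding in a strongly asynchronous transition state, whose limit is a Mukaiyama–Michael addition followed by collapse of the C1' enolate on the dimethoxycarbenium carbon. Either timing gives the same constitution, with the acetal carbon on the spiro centre and the CH2 next to the silyloxymethyl-bearing carbon; this regiochemistry is the only selectivity the step needs, and the matched polarisation of the two partners secures it. Ring B is closed as a six-membered carbocycle by [4+2] union of the four diene carbons with the exocyclic C1'=C2' bond, spiro-fused to the furanone at C1'. Cold dilute acid then cleaves the trimethylsilyl enol ether of 14 to the C4' ketone and induces β-elimination of one methoxy group, leaving the vinylogous ester 15, while the primary tert-butyldimethylsilyl ether and the prenyl ether tolerate this brief treatment. C1' and C2' are the two new stereocentres: suprafacial addition transfers the alkene geometry of 13 into their relative configuration, neither diene terminus becomes stereogenic so endo and exo approaches converge, and stepwise leakage would merely add the second diastereomer; nothing controls the absolute sense and nothing needs to, since both centres become planar in steps 9 and 10. The isolated prenyl alkene is no dienophile for an electron-rich diene, and without a Lewis acid the C3 carbonyl should not act as a heterodienophile. The closest known reaction type is the cycloaddition of 2-alkylidenebenzofuran-3(2H)-ones with 1,1-dialkoxy-3-silyloxybutadienes used to assemble grisan spirocycles.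

**Step 9**
Reactants: 15 6'-methoxy-6-methyl-4-(3-methylbut-2-enyloxy)-2'-[(tert-butyldimethylsilyloxy)methyl]gris-5'-ene-3,4'-dione
Product: 17 6'-methoxy-6-methyl-4-(3-methylbut-2-enyloxy)-2'-[(tert-butyldimethylsilyloxy)methyl]grisa-2',5'-diene-3,4'-dione (racemic; C1' the only stereocentre), via cross-conjugated trimethylsilyl dienol ether 16 (not isolated)
Conditions: Me3SiCl, LiN(SiMe3)2 (in situ quench), THF, −78 °C; solvent exchange; then Pd(OAc)2 (1.1 equiv), MeCN, rt
Reagents that add atoms: chlorotrimethylsilane, C[Si](C)(C)Cl (its silyl group is carried by 16 only and is lost again in 17)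
Why: Saegusa–Ito oxidation: C3' is the only enolisable carbon (C1' is quaternary and the C3 ketone has no α-hydrogen), and silyl chloride present during deprotonation traps the kinetic enolate before ring B can open by retro-Michael reaction. Divalent palladium forms the oxo-π-allyl complex and β-hydride elimination of H2' gives the cross-conjugated dienone, which removes the C2' stereocentre; the trisubstituted prenyl alkene is a poor ligand under these conditions.

**Step 10**
Reactants: 17 6'-methoxy-6-methyl-4-(3-methylbut-2-enyloxy)-2'-[(tert-butyldimethylsilyloxy)methyl]grisa-2',5'-diene-3,4'-dione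
Product: 19 methyl 2-{2-[(tert-butyldimethylsilyloxy)methyl]-4,6-dimethoxyphenoxy}-4-methyl-6-(3-methylbut-2-enyloxy)benzoate, via sodium 4'-phenolate 18 (not isolated)
Conditions: NaOMe (1.2 equiv), MeOH–THF, 0 °C to rt; then MeI (excess), DMF, rt
Reagents that add atoms: sodium methoxide, [Na+].[O-]C; iodomethane, CI
Why: Retro-Claisen fragmentation of a grisadienone, a known route to diphenyl ethers: methoxide adds to the strained, non-enolisable C3 ketone and the tetrahedral intermediate expels C1' as the para carbon of a phenolate, so aromatisation of ring B makes the cleavage irreversible and erases the last stereocentre. The phenolate is then O-methylated in the same flask (Williamson); C2' is meta to the phenolate oxygen, so no quinone methide can form from the silyloxymethyl group.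

**Step 11**
Reactants: 19 methyl 2-{2-[(tert-butyldimethylsilyloxy)methyl]-4,6-dimethoxyphenoxy}-4-methyl-6-(3-methylbut-2-enyloxy)benzoate
Product: 20 methyl 2-[2-(hydroxymethyl)-4,6-dimethoxyphenoxy]-4-methyl-6-(3-methylbut-2-enyloxy)benzoate (CNP0573678.0)
Conditions: Bu4NF, AcOH (1:1), THF, 0 °C to rt
Reagents that add atoms: none
Why: Fluoride-induced cleavage of a primary silyl ether; the acetic acid buffer protonates the alkoxide as it forms, which should suppress eight-membered lactonisation onto the ring A ester and Smiles-type migration. The ester, aryl ethers and prenyl group are inert.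

## Compound list

1 | 1,1-dimethoxyethene | C=C(OC)OC | starting material
2 | acetyl chloride | CC(=O)Cl | starting material
3 | 4,4-dimethoxybut-3-en-2-one | CC(=O)C=C(OC)OC | intermediate
4 | 1,1-dimethoxy-3-(trimethylsilyloxy)buta-1,3-diene | C=C(O[Si](C)(C)C)C=C(OC)OC | intermediate
5 | methyl 2,6-dihydroxy-4-methylbenzoate | COC(=O)c1c(O)cc(C)cc1O | starting material
6 | prenyl bromide (1-bromo-3-methylbut-2-ene) | CC(C)=CCBr | starting material
7 | methyl 2-hydroxy-4-methyl-6-(3-methylbut-2-enyloxy)benzoate | COC(=O)c1c(O)cc(C)cc1OCC=C(C)C | intermediate
8 | methyl bromoacetate | COC(=O)CBr | starting material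
9 | methyl 2-(2-methoxy-2-oxoethoxy)-4-methyl-6-(3-methylbut-2-enyloxy)benzoate | COC(=O)COc1cc(C)cc(OCC=C(C)C)c1C(=O)OC | intermediate
10 | methyl 3-hydroxy-6-methyl-4-(3-methylbut-2-enyloxy)benzofuran-2-carboxylate | COC(=O)c1oc2cc(C)cc(OCC=C(C)C)c2c1O | intermediate
11 | 6-methyl-4-(3-methylbut-2-enyloxy)benzofuran-3(2H)-one | CC(C)=CCOc1cc(C)cc2OCC(=O)c12 | intermediate
12 | (tert-butyldimethylsilyloxy)acetaldehyde | O=CCO[Si](C)(C)C(C)(C)C | starting material
13 | (Z)-2-[2-(tert-butyldimethylsilyloxy)ethylidene]-6-methyl-4-(3-methylbut-2-enyloxy)benzofuran-3(2H)-one | CC(C)=CCOc1cc(C)cc2O/C(=C\CO[Si](C)(C)C(C)(C)C)C(=O)c12 | intermediate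
14 | 6',6'-dimethoxy-6-methyl-4-(3-methylbut-2-enyloxy)-2'-[(tert-butyldimethylsilyloxy)methyl]-4'-(trimethylsilyloxy)gris-4'-en-3-one, racemic | CC(C)=CCOc1cc(C)cc2OC3(C(=O)c12)C(CO[Si](C)(C)C(C)(C)C)CC(O[Si](C)(C)C)=CC3(OC)OC | intermediate (not isolated)
15 | 6'-methoxy-6-methyl-4-(3-methylbut-2-enyloxy)-2'-[(tert-butyldimethylsilyloxy)methyl]gris-5'-ene-3,4'-dione, racemic, diastereomers not separated | CC(C)=CCOc1cc(C)cc2OC3(C(=O)c12)C(CO[Si](C)(C)C(C)(C)C)CC(=O)C=C3OC | intermediate
16 | 6'-methoxy-6-methyl-4-(3-methylbut-2-enyloxy)-2'-[(tert-butyldimethylsilyloxy)methyl]-4'-(trimethylsilyloxy)grisa-3',5'-dien-3-one, racemic | CC(C)=CCOc1cc(C)cc2OC3(C(=O)c12)C(CO[Si](C)(C)C(C)(C)C)C=C(O[Si](C)(C)C)C=C3OC | intermediate (not isolated)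
17 | 6'-methoxy-6-methyl-4-(3-methylbut-2-enyloxy)-2'-[(tert-butyldimethylsilyloxy)methyl]grisa-2',5'-diene-3,4'-dione, racemic | CC(C)=CCOc1cc(C)cc2OC3(C(=O)c12)C(CO[Si](C)(C)C(C)(C)C)=CC(=O)C=C3OC | intermediate
18 | sodium 3-[(tert-butyldimethylsilyloxy)methyl]-5-methoxy-4-[2-(methoxycarbonyl)-5-methyl-3-(3-methylbut-2-enyloxy)phenoxy]phenolate | COC(=O)c1c(OCC=C(C)C)cc(C)cc1Oc1c(CO[Si](C)(C)C(C)(C)C)cc([O-])cc1OC.[Na+] | intermediate (not isolated)
19 | methyl 2-{2-[(tert-butyldimethylsilyloxy)methyl]-4,6-dimethoxyphenoxy}-4-methyl-6-(3-methylbut-2-enyloxy)benzoate | COC(=O)c1c(OCC=C(C)C)cc(C)cc1Oc1c(CO[Si](C)(C)C(C)(C)C)cc(OC)cc1OC | intermediate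
20 | methyl 2-[2-(hydroxymethyl)-4,6-dimethoxyphenoxy]-4-methyl-6-(3-methylbut-2-enyloxy)benzoate | COC(=O)c1c(OCC=C(C)C)cc(C)cc1Oc1c(CO)cc(OC)cc1OC | target

## Step count and least certain steps

Total step count: 11. Longest linear sequence: 9 steps (steps 3 to 11, from 5 to 20). The diene branch (steps 1 and 2) joins at step 8.

**Step 8 (key step).**
- *Risk.* The cycloaddition is most likely to be sluggish. The oxygen O1 on the α carbon and the donor-substituted ring A weaken the acceptor, and the inward-pointing methoxy group of 4 disfavours its s-cis conformation. Long heating then favours decay of the diene. It also favours interruption of the asynchronous process after the first bond, either by silyl transfer to the enolate or by closure through the enolate oxygen. The latter is the hetero-Diels–Alder mode of the fixed s-cis enone, helped by aromatisation of the furan ring.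
- *Fallback.* A base-catalysed double Michael annulation builds ring B through C1'–C6' and C1'–C2' instead. It sets out from 11 and 12 and returns at 15.
  - Wittig reaction of 12 with Ph3P=CHCHO gives (E)-4-(tert-butyldimethylsilyloxy)but-2-enal F1.
  - Lithium methoxyacetylide, generated from 2-chloro-1,1-dimethoxyethane and LiNEt2, adds to F1 to give (E)-6-(tert-butyldimethylsilyloxy)-1-methoxyhex-4-en-1-yn-3-ol F2.
  - MnO2 oxidises F2 to (E)-6-(tert-butyldimethylsilyloxy)-1-methoxyhex-4-en-1-yn-3-one F3.
  - The enolate of 11 (catalytic KOtBu, THF–tBuOH) adds through C2 first to the alkoxyalkyne terminus and then to the enone terminus of F3, giving 15.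

**Step 7.**
- *Risk.* The enolisable aldehyde may self-condense. A second molecule of 11 may add to the freshly formed enone. The double bond may migrate under base toward the silyloxy-bearing carbon.
- *Fallback.* A directed aldol reaction with separate dehydration sets out from 11 and returns at 13.
  - LiN(SiMe3)2 in THF at −78 °C followed by 12 gives 2-[2-(tert-butyldimethylsilyloxy)-1-hydroxyethyl]-6-methyl-4-(3-methylbut-2-enyloxy)benzofuran-3(2H)-one F4.
  - MsCl and Et3N convert F4 into its methanesulfonate F5.
  - DBU induces E1cB elimination of F5 to 13.

**Step 9.**
- *Risk.* Ring B may open by retro-Michael reaction at the enolate stage. Compound 16 may be protodesilylated back to 15 by the acetic acid that is liberated. Divalent palladium may engage the prenyl alkene.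
- *Fallback.* A metal-free sulfur-based dehydrogenation sets out from 15 and returns at 17. The lithium enolate of 15 (LiN(SiMe3)2, THF, −78 °C) is treated with N-tert-butylbenzenesulfinimidoyl chloride. The resulting 3'-(N-tert-butyl-S-phenylsulfinimidoyl) adduct F6 undergoes intramolecular syn elimination at low temperature to 17.

**Step 10.**
- *Risk.* Methoxide attack at the hindered C3 carbonyl may be slow relative to reversible conjugate addition to the dienone. Surplus methoxide may consume the methylating agent so that O-methylation stays incomplete. The silyl ether may be partly lost.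
- *Fallback.* Hydrolytic opening sets out from 17 and returns at 19. Aqueous LiOH in THF opens 17, and the carboxylate that forms cannot re-close. This gives 2-{2-[(tert-butyldimethylsilyloxy)methyl]-4-hydroxy-6-methoxyphenoxy}-4-methyl-6-(3-methylbut-2-enyloxy)benzoic acid F7. One treatment with MeI and K2CO3 in DMF methylates the acid and the phenol together to give 19.

**Step 1.**
- *Risk.* Chloride may dealkylate the dimethoxycarbenium intermediate, which collapses it to the β-keto ester level. Compound 1 may polymerise under acid catalysis.
- *Fallback.* A route without the ketene acetal sets out from 2 and returns at 3. AlCl3-promoted addition of 2 to 1,1-dichloroethene gives 4,4,4-trichlorobutan-2-one F8. This loses HCl on distillation to give 4,4-dichlorobut-3-en-2-one F9. Two addition–eliminations with NaOMe in MeOH give 3.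

## Further compounds

F1 | step 8 | (E)-4-(tert-butyldimethylsilyloxy)but-2-enal | O=C/C=C/CO[Si](C)(C)C(C)(C)C
F2 | step 8 | (E)-6-(tert-butyldimethylsilyloxy)-1-methoxyhex-4-en-1-yn-3-ol, racemic | COC#CC(O)/C=C/CO[Si](C)(C)C(C)(C)C
F3 | step 8 | (E)-6-(tert-butyldimethylsilyloxy)-1-methoxyhex-4-en-1-yn-3-one | COC#CC(=O)/C=C/CO[Si](C)(C)C(C)(C)C
F4 | step 7 | 2-[2-(tert-butyldimethylsilyloxy)-1-hydroxyethyl]-6-methyl-4-(3-methylbut-2-enyloxy)benzofuran-3(2H)-one, racemic diastereomer mixture | CC(C)=CCOc1cc(C)cc2OC(C(O)CO[Si](C)(C)C(C)(C)C)C(=O)c12
F5 | step 7 | methanesulfonate of F4, racemic diastereomer mixture | CC(C)=CCOc1cc(C)cc2OC(C(OS(C)(=O)=O)CO[Si](C)(C)C(C)(C)C)C(=O)c12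
F6 | step 9 | 3'-(N-tert-butyl-S-phenylsulfinimidoyl) derivative of 15, racemic | CC(C)=CCOc1cc(C)cc2OC3(C(=O)c12)C(CO[Si](C)(C)C(C)(C)C)C(S(=NC(C)(C)C)c1ccccc1)C(=O)C=C3OC
F7 | step 10 | 2-{2-[(tert-butyldimethylsilyloxy)methyl]-4-hydroxy-6-methoxyphenoxy}-4-methyl-6-(3-methylbut-2-enyloxy)benzoic acid | OC(=O)c1c(OCC=C(C)C)cc(C)cc1Oc1c(CO[Si](C)(C)C(C)(C)C)cc(O)cc1OC
F8 | step 1 | 4,4,4-trichlorobutan-2-one | CC(=O)CC(Cl)(Cl)Cl
F9 | step 1 | 4,4-dichlorobut-3-en-2-one | CC(=O)C=C(Cl)Cl
A1 | alternative 1 | methyl 4-{2-[(tert-butyldimethylsilyloxy)methyl]-4,6-dimethoxyphenoxy}-6-methyl-2-oxo-2H-pyran-3-carboxylate | COC(=O)C1=C(Oc2c(CO[Si](C)(C)C(C)(C)C)cc(OC)cc2OC)C=C(C)OC1=O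
A2 | alternative 1 | methyl 2-methoxy-4-methyl-6-{2-[(tert-butyldimethylsilyloxy)methyl]-4,6-dimethoxyphenoxy}benzoate | COC(=O)c1c(OC)cc(C)cc1Oc1c(CO[Si](C)(C)C(C)(C)C)cc(OC)cc1OC
A3 | alternative 1 | 2-[(tert-butyldimethylsilyloxy)methyl]-4,6-dimethoxyphenol | COc1cc(CO[Si](C)(C)C(C)(C)C)c(O)c(OC)c1
A4 | alternative 1 | methyl 2-hydroxy-4-methyl-6-{2-[(tert-butyldimethylsilyloxy)methyl]-4,6-dimethoxyphenoxy}benzoate | COC(=O)c1c(O)cc(C)cc1Oc1c(CO[Si](C)(C)C(C)(C)C)cc(OC)cc1OC
A5 | alternative 2 | methyl 2-[(7,7-dimethoxy-2,4,6-trioxoheptyl)oxy]-4-methyl-6-(3-methylbut-2-enyloxy)benzoate | COC(=O)c1c(OCC=C(C)C)cc(C)cc1OCC(=O)CC(=O)CC(=O)C(OC)OC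
A6 | alternative 2 | methyl 2-[2-(dimethoxymethyl)-4,6-dihydroxyphenoxy]-4-methyl-6-(3-methylbut-2-enyloxy)benzoate | COC(=O)c1c(OCC=C(C)C)cc(C)cc1Oc1c(C(OC)OC)cc(O)cc1O
A7 | alternative 2 | 1,1-dimethoxypentane-2,4-dione | CC(=O)CC(=O)C(OC)OC
A8 | alternative 2 | methyl 2-(2-formyl-4,6-dimethoxyphenoxy)-4-methyl-6-(3-methylbut-2-enyloxy)benzoate | COC(=O)c1c(OCC=C(C)C)cc(C)cc1Oc1c(C=O)cc(OC)cc1OC
A9 | alternative 3 | tert-butyl{[2-(3,3-diethoxyprop-1-ynyloxy)-3,5-dimethoxyphenyl]methoxy}dimethylsilane | CCOC(OCC)C#COc1c(CO[Si](C)(C)C(C)(C)C)cc(OC)cc1OC
A10 | alternative 3 | 3-methylcyclobut-2-en-1-one | CC1=CC(=O)C1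
A11 | alternative 3 | 2-(diethoxymethyl)-5-methyl-3-{2-[(tert-butyldimethylsilyloxy)methyl]-4,6-dimethoxyphenoxy}phenol | CCOC(OCC)c1c(O)cc(C)cc1Oc1c(CO[Si](C)(C)C(C)(C)C)cc(OC)cc1OC
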